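**Plan**

- Retrosynthesis: after the phenol O–Si bond, the ester is cut on both sides of its carbonyl carbon (C19–O–C(=O) and C(=O)–Cα). This gives three pieces: ent-labda-8(17),13(16),14-trien-19-ol (12), carbon monoxide and the (E)-styryl iodide 14.
- Enabling feature: the ester carbonyl is a single carbon held between the neopentyl C19 oxygen (axial CH2O on C4 of ring A) and the sp2 α-carbon of the 4-oxystyryl unit. It can therefore enter as CO in a three-component Pd carbonylation that forms the acyl C–Cα bond and the ester C–O bond in one operation.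
- The terpene half is cut back to andrographolide. Its lactone carbons (C16 carbonyl, C13, C14 carbinol, C15 CH2O) map onto the 2-substituted buta-1,3-diene C16=C13–C14=C15; the C3 and C14 hydroxyls are deleted.
- Forward: no ring is built, rings A/B are bought. Order: C14 deoxygenation by SN2′ hydride, C3 deoxygenation (Barton–McCombie), butenolide → Z-enediol → dibromide → zinc 1,4-elimination to the diene, then the chain is joined by carbonylation and the phenol is freed.
- Stereochemistry: C4, C5, C9 and C10 come unchanged from andrographolide; the E olefin comes from a Takai olefination and is retained through oxidative addition and CO insertion.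

Key step: step 13

Remark: labdane numbering is used throughout. The target has the ent-labdane configuration (4R,5S,9R,10S) with the C4 oxymethyl group cis to the C10 methyl (C19), which is the configuration of andrographolide.

**Route**

Step 1
Reactants: 1 andrographolide
Product: 2 3,19-O-isopropylideneandrographolide
Conditions: 2,2-dimethoxypropane, PPTS (cat.), CH2Cl2–DMSO, 40 °C
Reagents that add atoms: 2,2-dimethoxypropane, COC(C)(C)OC
Why: Acid-catalysed transacetalisation ties the cis-related C3 and C19 hydroxyls of the 1,3-diol into a six-membered acetonide and leaves the allylic C14 hydroxyl free, with no stereocentre changed.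

Step 2
Reactants: 2 3,19-O-isopropylideneandrographolide
Product: 3 14-O-acetyl-3,19-O-isopropylideneandrographolide
Conditions: Ac2O (neat), 120–140 °C, 1 h
Reagents that add atoms: acetic anhydride, CC(=O)OC(C)=O
Why: O-acetylation of the only free hydroxyl turns C14–O into a leaving group for the next step, and base-free conditions are chosen so that acetic acid is not eliminated towards the 11,12-ene.

Step 3
Reactants: 3 14-O-acetyl-3,19-O-isopropylideneandrographolide
Product: 4 14-deoxy-3,19-O-isopropylideneandrographolide
Conditions: NaBH4 (1.2 equiv), THF–MeOH, −20 → 0 °C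
Reagents that add atoms: none
Why: Hydride adds to C12, the β-carbon of the α-alkylidene lactone, and the enolate expels the C14 acetate (conjugate reduction–E1cB, overall SN2′), which moves the double bond into the ring as the C13=C14 butenolide and deletes the C14 stereocentre, in line with the known addition–elimination of thiols and amines to 14-acyl andrographolides.

Step 4
Reactants: 4 14-deoxy-3,19-O-isopropylideneandrographolide
Product: 5 14-deoxyandrographolide
Conditions: AcOH–H2O (7:3), rt
Reagents that add atoms: none
Why: Mild aqueous acid hydrolyses the acetonide without isomerising the 8(17)-methylene or opening the butenolide.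

Step 5
Reactants: 5 14-deoxyandrographolide
Product: 6 19-O-(tert-butyldimethylsilyl)-14-deoxyandrographolide
Conditions: TBSCl (1.1 equiv), imidazole, DMF, 0 °C
Reagents that add atoms: tert-butyldimethylsilyl chloride, CC(C)(C)[Si](C)(C)Cl
Why: Silylation distinguishes the primary C19 hydroxyl from the more hindered secondary C3 hydroxyl on steric grounds.

Step 6
Reactants: 6 19-O-(tert-butyldimethylsilyl)-14-deoxyandrographolide
Product: 7 3-O-(imidazol-1-ylthiocarbonyl)-19-O-(tert-butyldimethylsilyl)-14-deoxyandrographolide
Conditions: 1,1'-thiocarbonyldiimidazole (3 equiv), DMAP (cat.), ClCH2CH2Cl, 80 °C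
Reagents that add atoms: 1,1'-thiocarbonyldiimidazole, S=C(n1ccnc1)n1ccnc1
Why: Neutral thioacylation of the remaining secondary hydroxyl (first half of a Barton–McCombie deoxygenation) avoids the strong base of xanthate formation, which the γ-acidic butenolide would not tolerate.

Step 7
Reactants: 7 3-O-(imidazol-1-ylthiocarbonyl)-19-O-(tert-butyldimethylsilyl)-14-deoxyandrographolide
Product: 8 19-O-(tert-butyldimethylsilyl)andrograpanin [ent-19-silyloxylabda-8(17),13-dien-16,15-olide]
Conditions: Bu3SnH (2 equiv), AIBN (cat.), toluene, 100 °C
Reagents that add atoms: none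
Why: Barton–McCombie radical deoxygenation, in which the stannyl radical adds to C=S, β-scission gives the secondary C3 radical and this takes hydrogen from the stannane; C3 becomes CH2, so no stereocentre is at stake and the quaternary C4 is untouched.

Step 8
Reactants: 8 19-O-(tert-butyldimethylsilyl)andrograpanin
Product: 9 (13Z)-19-(tert-butyldimethylsilyloxy)-ent-labda-8(17),13-diene-15,16-diol
Conditions: DIBAL-H (4.5 equiv), CH2Cl2, −78 → 0 °C; aqueous Rochelle salt work-up
Reagents that add atoms: none
Why: Excess DIBAL-H reduces the butenolide by 1,2-addition to the ring-opened diol, so the cis relation of C15 and C16 across C13=C14 in the ring is carried over as the Z-enediol, while the silyl ether and the isolated alkene are inert.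

Step 9
Reactants: 9 (13Z)-19-(tert-butyldimethylsilyloxy)-ent-labda-8(17),13-diene-15,16-diol
Product: 10 (13Z)-15,16-dibromo-19-(tert-butyldimethylsilyloxy)-ent-labda-8(17),13-diene
Conditions: CBr4, PPh3, CH2Cl2, −20 → 0 °C; used crude
Reagents that add atoms: carbon tetrabromide, BrC(Br)(Br)Br
Why: Appel bromination under neutral conditions converts both primary allylic hydroxyls into bromides without acid that could cleave the silyl ether; allylic transposition or E/Z scrambling of the bromide would be harmless because every isomer of the dibromide should converge on the same diene in step 10.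

Step 10
Reactants: 10 (13Z)-15,16-dibromo-19-(tert-butyldimethylsilyloxy)-ent-labda-8(17),13-diene
Product: 11 19-(tert-butyldimethylsilyloxy)-ent-labda-8(17),13(16),14-triene
Conditions: activated Zn dust, THF, 0 °C → rt
Reagents that add atoms: none
Why: Zinc-mediated reductive 1,4-elimination of the 1,4-dibromo-2-ene (the vinylogous counterpart of vicinal debromination) expels both bromides and shifts the π-bond to give the 2-substituted buta-1,3-diene C16=C13–C14=C15.

Step 11
Reactants: 11 19-(tert-butyldimethylsilyloxy)-ent-labda-8(17),13(16),14-triene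
Product: 12 ent-labda-8(17),13(16),14-trien-19-ol
Conditions: TBAF, THF, rt → 40 °C
Reagents that add atoms: none
Why: Fluoride cleaves the neopentyl silyl ether, and the triene carries no group that is sensitive to TBAF.

Step 12
Reactants: 13 4-(tert-butyldimethylsilyloxy)benzaldehyde
Product: 14 (E)-tert-butyl[4-(2-iodoethenyl)phenoxy]dimethylsilane
Conditions: CHI3 (2 equiv), CrCl2 (6 equiv), THF, 0 °C → rt
Reagents that add atoms: iodoform, IC(I)I
Why: Takai iodo-olefination of the aryl aldehyde should favour the E-iodoalkene because the β-oxido chromium adduct eliminates from the arrangement that keeps aryl and iodine apart, and any minor Z isomer is removed by chromatography.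

Step 13
Reactants: 12 ent-labda-8(17),13(16),14-trien-19-ol; 14 (E)-tert-butyl[4-(2-iodoethenyl)phenoxy]dimethylsilane; 15 carbon monoxide
Product: 17 ent-labda-8(17),13(16),14-trien-19-yl (E)-3-[4-(tert-butyldimethylsilyloxy)phenyl]prop-2-enoate, via acylpyridinium iodide 16 (not isolated)
Conditions: 14 (1.5 equiv), Pd2(dba)3 (2.5 mol %), Xantphos (6 mol %), CO (1 atm), DMAP (1.5 equiv), i-Pr2NEt (2 equiv), MeCN–toluene, 50 °C
Reagents that add atoms: none
Why: Pd(0) inserts into the vinylic C–I bond of 14 with retention of the E geometry, CO then inserts into the Pd–C(sp2) bond, which creates the C(carbonyl)–Cα bond of the cinnamate, and DMAP takes the acyl group off palladium as acylpyridinium salt 16, which acylates the neopentyl C19 hydroxyl of 12 while the amine base takes up HI and Pd(0) re-enters the cycle. The closest known reaction type is the Heck carbonylation (alkoxycarbonylation) of vinyl halides, run here with a nucleophilic acyl-transfer relay of the kind used for hindered alcohols. No ring is closed and no stereocentre is formed; the four ring stereocentres of 12 are remote and untouched, and the E double bond is carried over from 14. The step needs chemoselectivity for CO insertion and O-acylation over Heck-type insertion of the styryl–Pd or acyl–Pd species into the 13(16),14-diene and the 8(17)-methylene of 12: under a CO atmosphere CO insertion into an alkenyl–Pd bond is faster than intermolecular alkene insertion, no Pd–H is generated that could isomerise the exocyclic alkenes, and C19–OH is the only free hydroxyl because the phenol is masked as its silyl ether.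

Step 14
Reactants: 17 ent-labda-8(17),13(16),14-trien-19-yl (E)-3-[4-(tert-butyldimethylsilyloxy)phenyl]prop-2-enoate
Product: 18 ent-labda-8(17),13(16),14-trien-19-yl (E)-3-(4-hydroxyphenyl)prop-2-enoate (CNP0131099.1)
Conditions: TBAF, AcOH (1:1), THF, 0 °C
Reagents that add atoms: none
Why: Buffered fluoride removes the aryl silyl ether at 0 °C, while the acetic acid keeps the phenoxide from attacking or isomerising the cinnamate.

**Compound list**

1 | andrographolide, (3R,4R,5S,9R,10S,12E,14S)-ent-3,14,19-trihydroxylabda-8(17),12-dien-16,15-olide | O=C1OC[C@@H](O)/C1=C\C[C@@H]2C(=C)CC[C@@H]3[C@](C)(CO)[C@H](O)CC[C@@]23C | starting material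
2 | 3,19-O-isopropylideneandrographolide (1,3-dioxane across O3 and O19, free 14S-OH) | O=C1OC[C@@H](O)/C1=C\C[C@@H]2C(=C)CC[C@@H]3[C@]4(C)COC(C)(C)O[C@@H]4CC[C@@]23C | intermediate
3 | 14-O-acetyl-3,19-O-isopropylideneandrographolide | O=C1OC[C@@H](OC(C)=O)/C1=C\C[C@@H]2C(=C)CC[C@@H]3[C@]4(C)COC(C)(C)O[C@@H]4CC[C@@]23C | intermediate
4 | 14-deoxy-3,19-O-isopropylideneandrographolide (C13=C14 butenolide, C11–C12 saturated) | O=C1OCC=C1CC[C@@H]2C(=C)CC[C@@H]3[C@]4(C)COC(C)(C)O[C@@H]4CC[C@@]23C | intermediate
5 | 14-deoxyandrographolide, ent-3,19-dihydroxylabda-8(17),13-dien-16,15-olide | O=C1OCC=C1CC[C@@H]2C(=C)CC[C@@H]3[C@](C)(CO)[C@H](O)CC[C@@]23C | intermediate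
6 | 19-O-(tert-butyldimethylsilyl)-14-deoxyandrographolide | O=C1OCC=C1CC[C@@H]2C(=C)CC[C@@H]3[C@](C)(CO[Si](C)(C)C(C)(C)C)[C@H](O)CC[C@@]23C | intermediate
7 | 3-O-(imidazol-1-ylthiocarbonyl)-19-O-(tert-butyldimethylsilyl)-14-deoxyandrographolide | O=C1OCC=C1CC[C@@H]2C(=C)CC[C@@H]3[C@](C)(CO[Si](C)(C)C(C)(C)C)[C@H](OC(=S)n4ccnc4)CC[C@@]23C | intermediate
8 | 19-O-(tert-butyldimethylsilyl)andrograpanin, (4R,5S,9R,10S)-ent-19-silyloxylabda-8(17),13-dien-16,15-olide | O=C1OCC=C1CC[C@@H]2C(=C)CC[C@@H]3[C@](C)(CO[Si](C)(C)C(C)(C)C)CCC[C@@]23C | intermediate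
9 | (13Z)-19-(tert-butyldimethylsilyloxy)-ent-labda-8(17),13-diene-15,16-diol | OC/C=C(\CO)CC[C@@H]1C(=C)CC[C@@H]2[C@](C)(CO[Si](C)(C)C(C)(C)C)CCC[C@@]12C | intermediate
10 | (13Z)-15,16-dibromo-19-(tert-butyldimethylsilyloxy)-ent-labda-8(17),13-diene | BrC/C=C(\CBr)CC[C@@H]1C(=C)CC[C@@H]2[C@](C)(CO[Si](C)(C)C(C)(C)C)CCC[C@@]12C | intermediate
11 | 19-(tert-butyldimethylsilyloxy)-ent-labda-8(17),13(16),14-triene | C=CC(=C)CC[C@@H]1C(=C)CC[C@@H]2[C@](C)(CO[Si](C)(C)C(C)(C)C)CCC[C@@]12C | intermediate
12 | (4R,5S,9R,10S)-ent-labda-8(17),13(16),14-trien-19-ol | C=CC(=C)CC[C@@H]1C(=C)CC[C@@H]2[C@](C)(CO)CCC[C@@]12C | intermediate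
13 | 4-(tert-butyldimethylsilyloxy)benzaldehyde | O=Cc1ccc(O[Si](C)(C)C(C)(C)C)cc1 | starting material
14 | (E)-tert-butyl[4-(2-iodoethenyl)phenoxy]dimethylsilane | I/C=C/c1ccc(O[Si](C)(C)C(C)(C)C)cc1 | intermediate
15 | carbon monoxide | [C-]#[O+] | starting material
16 | 1-{(E)-3-[4-(tert-butyldimethylsilyloxy)phenyl]prop-2-enoyl}-4-(dimethylamino)pyridinium iodide | CN(C)c1cc[n+](C(=O)/C=C/c2ccc(O[Si](C)(C)C(C)(C)C)cc2)cc1.[I-] | intermediate
17 | ent-labda-8(17),13(16),14-trien-19-yl (E)-3-[4-(tert-butyldimethylsilyloxy)phenyl]prop-2-enoate | C=CC(=C)CC[C@@H]1C(=C)CC[C@@H]2[C@](C)(COC(=O)/C=C/c3ccc(O[Si](C)(C)C(C)(C)C)cc3)CCC[C@@]12C | intermediate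
18 | ent-labda-8(17),13(16),14-trien-19-yl (E)-3-(4-hydroxyphenyl)prop-2-enoate, CNP0131099.1 | C=CC(=C)CC[C@@H]1C(=C)CC[C@@H]2[C@](C)(COC(=O)/C=C/c3ccc(O)cc3)CCC[C@@]12C | target

**Step count and risks**

Total step count: 14. Longest linear sequence: 13 steps (steps 1–11, 13 and 14, from andrographolide).

Steps most likely to fail:

1. Step 13. The acyl–palladium or acylpyridinium species may be captured too slowly by the hindered neopentyl alcohol, so that it is diverted by hydrolysis or by Heck-type insertion into the diene of 12. The fallback sets out from 12 and comes back at 17, and it builds the Cα=Cβ bond instead of the acyl C–Cα bond. Alcohol 12 is esterified with diethylphosphonoacetic acid (DCC, DMAP, CH2Cl2) to give ent-labda-8(17),13(16),14-trien-19-yl 2-(diethoxyphosphoryl)acetate F1. F1 is then condensed with aldehyde 13 in a Horner–Wadsworth–Emmons olefination under Masamune–Roush conditions (LiCl, DBU, MeCN), which should give the E-enoate 17.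

2. Step 3. Borohydride may reduce the product butenolide further, or the medium may eliminate acetic acid towards the 11,12-didehydro dienolide before hydride adds. The fallback sets out from 2 and comes back at 4, and it separates reduction from elimination. With the C14 hydroxyl left free (its alkoxide is a poor leaving group), conjugate reduction of the alkylidene lactone with L-Selectride (THF, −78 °C) should give 12,13-dihydro-3,19-O-isopropylideneandrographolide F2 as a mixture of C13 epimers. Mesylation (MsCl, Et3N, CH2Cl2, 0 °C → rt) gives the 14-O-mesyl derivative F3, which loses methanesulfonate by E1cB in the same flask to give butenolide 4.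

3. Step 9. Activation of the Z-enediol may lead to cyclodehydration to the 2,5-dihydrofuran, and the allylic dibromide may decompose on handling. The fallback sets out from 9 and comes back at 11, bypassing 10. Direct reductive 1,4-elimination of the 2-ene-1,4-diol with low-valent titanium (TiCl3/LiAlH4, THF, reflux) removes both allylic C–O bonds through the titanium alkoxides and makes no new isolable compound.

**Further compounds**

F1 | step 13 | ent-labda-8(17),13(16),14-trien-19-yl 2-(diethoxyphosphoryl)acetate | C=CC(=C)CC[C@@H]1C(=C)CC[C@@H]2[C@](C)(COC(=O)CP(=O)(OCC)OCC)CCC[C@@]12C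
F2 | step 3 | 12,13-dihydro-3,19-O-isopropylideneandrographolide (C13 epimers) | O=C1OC[C@@H](O)C1CC[C@@H]2C(=C)CC[C@@H]3[C@]4(C)COC(C)(C)O[C@@H]4CC[C@@]23C
F3 | step 3 | 14-O-methanesulfonyl-12,13-dihydro-3,19-O-isopropylideneandrographolide (C13 epimers) | O=C1OC[C@@H](OS(C)(=O)=O)C1CC[C@@H]2C(=C)CC[C@@H]3[C@]4(C)COC(C)(C)O[C@@H]4CC[C@@]23C
F0 | step 9 | none | none
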